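## The problem

Numbering throughout: C1 (fusion CH), C2 (carbinol), C3 (isopropyl), C4 (acyloxy), C5 (CH2), C6 (methyl-bearing fusion carbon), C7 (apex). β is the face of the six-membered ring on which C7 lies, α the opposite face (that of H1 and the C6 methyl). Exo at C7 means pointing away from the six-membered ring.

Target 23 is a cyclohexane cis-fused to a cyclopropane (C1–C6–C7) with a quaternary methyl on C6 and a 3-oxobutyl chain exo on C7; its configuration is (1R,2S,3S,4R,6S,7R). The six stereocentres form two groups: the cyclopropane triad C1/C6/C7, and the ring triad C2/C3/C4, whose hydroxyl, isopropyl and acyloxy groups are all α and mutually cis. In the half-chair that keeps isopropyl equatorial both oxygens are axial, and H2, H3 and H4 all lie on the β face under the cyclopropane. The triad is therefore a kinetic arrangement that reductions from the open α face cannot deliver. The cyclopropane is the only stereochemical element present before the triad, and its influence is strongest at C2, so control has to be relayed C1 → C2 → C3 → C4. The fragile groups are the (Z)-cinnamate (Z→E isomerisation, conjugate reduction, acyl migration to the syn-axial C2 hydroxyl), the secondary cyclopropylcarbinol (ionisation in acid) and the methyl ketone (hydride, enolisation); the two ring oxygens must also be told apart. The enabling feature is that the C1–C6 bond, with methyl on C6 and a carbon substituent on C7, is the double bond of a 1-methylcyclopropene-3-carboxylate, while C2–C5, with oxygen on C2 and C4 and isopropyl on C3, map onto a 1,1,3-trioxygenated 2-isopropylbuta-1,3-diene.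

## Retrosynthesis

**Ester and last protecting group (23 ⇐ 22 ⇐ 21 ⇐ 19 + 20).** The O–Si bond at C2 is cut last, the cis alkene of the cinnamate is read as an alkyne, and the C4 O–acyl bond is cut to alcohol 19 and acid chloride 20. Placing the cinnamate at the very end keeps it away from every hydride, copper hydride and basic step. Making the Z alkene by syn addition of hydrogen to ynoate 21 avoids carrying a Z acid through carboxyl activation. The forward steps must acylate a hindered hydroxyl, stop the hydrogenation at the alkene, and desilylate without base.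

**Side chain (19 ⇐ 18 ⇐ 16 + 17; 16 ⇐ 15).** The chain is cut at the bond between the first and second chain carbons (a Wittig C=C in enone 18), giving aldehyde 16 and ylide 17; 16 returns to primary alcohol 15. Building the ketone only after the last ring hydride step removes the need for a ketone protecting group, which an earlier chain construction would require. The forward steps need a primary-selective oxidation beside a free secondary hydroxyl and a conjugate reduction that spares the cyclopropane.

**C4 carbinol and oxygen differentiation (15 ⇐ 14 ⇐ 13 ⇐ 12).** The C4–H bond is cut to ketone 13, and both silyl ethers to keto-diol 12. Reducing C4 while C2 is already silylated leaves exactly the hydroxyl that must be acylated free, so the two oxygens are differentiated by the order of events. The reduction must deliver hydride from the β face, which a bulky hydride does by equatorial attack next to an equatorial isopropyl group.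

**C2–O and C3–H (12 ⇐ 11 ⇐ 10).** The C3–H bond is cut to the C3–O bond of epoxy ketone 11, and both epoxide C–O bonds are cut to the alkene of enone 10. Reducing a C2 ketone, or hydrogenating a C3=C4 enol ether, would have to bring hydrogen to the hindered β face. Here the C2–O bond is instead made from the open α face by conjugate attack next to the cyclopropane, where the facial bias is largest. Enone 10 carries only the three cyclopropane stereocentres. The forward steps need α-face epoxidation and protonation of C3 from the β face.

**Carbonyl transposition (10 ⇐ 9 ⇐ 8).** No skeletal bond is cut: the C4 carbonyl and C2=C3 alkene of 10 are traced to the C2 carbonyl and C4 enol ether of vinylogous ester 8 through allylic alcohol 9, and the hydroxymethyl group to the C7 ester. One reduction then does two jobs, and the alkene is placed at C2=C3 without an oxidation step.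

**Cycloaddition (8 ⇐ 7 ⇐ 3 + 6).** C1–C2 and C5–C6 are cut, giving cyclopropene ester 3 and diene 6 by way of cycloadduct 7. Cutting a cyclopropane bond instead (C1–C7 or C6–C7) would leave the three cyclopropane centres to be set against a substituted cyclohexane. This cut derives C1 and C6 from the single stereocentre of 3 and reduces the problem to two small fragments. The forward reaction must add anti to the ester and join the CH2 terminus of 6 to the methyl-bearing carbon. The ketene-acetal oxygens of 6 provide reactivity and regiocontrol and become the C2 carbonyl that drives the transposition; the C3 oxygen of 6 becomes O4 of the target.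

**Fragments (3 ⇐ 1 + 2; 6 ⇐ 5 ⇐ 4).** Cyclopropene 3 is cut at its two ring bonds to the carbene carbon, giving propyne 1 and diazo ester 2. Diene 6 comes from enol ether 5 by γ-deprotonation and O-silylation, and 5 from commercial keto ester 4. Only the cyclopropenation has to be enantioselective.

## Roads not taken

**Alternative 1:** The cut is at the C6–CH3 bond and the bond from C7 to the side chain, on cyclopropene A1, with the six-membered ring still open. In the forward step a methylcopper reagent adds across A1 on the face away from the silyloxymethyl group, and the cyclopropylcopper is trapped by conjugate addition to the four-carbon enone, giving A2.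
- Merits: the quaternary methyl and the complete oxobutyl chain arrive in one operation, and all three cyclopropane centres follow from one stereocentre. On the side chain this road is clearly better than the chosen one, which spends three steps and a protect/deprotect pair on it.
- Weak points: the six-membered ring still has to be closed with three contiguous stereocentres built on a chain, with a free methyl ketone competing in any enolate chemistry. Methyl delivery to the substituted alkene carbon must be enforced by the directing group, and conjugate addition of a secondary cyclopropylcopper is sluggish. A1 needs the same kind of enantioselective cyclopropenation as 3.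
- Comparison: the chosen plan forms the six-membered ring and the cyclopropane centres together in step 4 and relays the ring triad from the rigid bicycle.

**Alternative 2:** The cut is C1–C7. The kinetic lithium enolate of cyclohexanone A3 displaces the allylic chloride in an SN2′ sense and closes the cyclopropane, giving vinyl ketone A4.
- Merits: C3 and C4 are set on a plain cyclohexanone before the cyclopropane exists, and only the C2 ketone remains to be reduced. For the ring triad this is arguably better than the chosen plan, which relays it from the cyclopropane over four steps. The vinyl group is a convenient handle for the chain.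
- Weak points: A3 needs the quaternary C6 centre with a chloropropenyl arm set absolutely, in addition to C3 and C4. The configuration at C7 (vinyl exo or endo) depends on the geometry of the displacement and is not secured by any element of the substrate.
- Comparison: the chosen plan sets C1, C6 and C7 from one catalytically made stereocentre and places the C7 substituent exo by facial selection.

**Alternative 3:** The cuts are C4–C5 and C6–C7. A dialkylaluminium chloride activates the aldehyde of A5, the isopropenyl CH2 attacks it, and the tertiary C6 cation is captured by the γ C–Sn bond to close the cyclopropane, giving A6.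
- Merits: both rings form in one step. A6 has C4–OH free, C2 silylated and the chain ketone protected, which is the pattern the endgame needs. In this respect it is better than the chosen route, which needs silylation, selective desilylation and late chain construction.
- Weak points: A5 is an acyclic aldehyde with four stereocentres, one of them a secondary α-stannyl carbon. A chair-like cyclisation would tend to place the new hydroxyl equatorial, trans to isopropyl, opposite to the target. The tertiary cation can lose a proton instead of closing the three-membered ring, and tin is stoichiometric.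
- Comparison: the chosen plan starts from three-, four- and nine-carbon fragments made in one or two steps.

Key step: step 4

Assumption: Rh2(5R-MEPY)4 is taken to give the (1R)-cyclopropene from propyne, by analogy with the sense of induction known for other terminal alkynes; were the sense opposite, the 5S catalyst would be used (MEPY = methyl 2-oxopyrrolidine-5-carboxylate, bound as its amidate).

## Route

Step 1
Reactants: 1 propyne; 2 ethyl diazoacetate
Product: 3 ethyl (1R)-2-methylcycloprop-2-ene-1-carboxylate
Conditions: Rh2(5R-MEPY)4 (1 mol %), excess 1, CH2Cl2, slow addition of 2, 25 °C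
Reagents that add atoms: none
Why: Rhodium-carbenoid cyclopropenation of a terminal alkyne; the chiral carboxamidate ligands differentiate the faces of the carbenoid, so the single stereocentre (future C7) is set here.

Step 2
Reactants: 4 ethyl 2-acetyl-3-methylbutanoate
Product: 5 ethyl 3-ethoxy-2-(propan-2-yl)but-2-enoate (E/Z mixture)
Conditions: HC(OEt)3, EtOH, H2SO4 (cat.), 25 °C; then distillation from KHSO4
Reagents that add atoms: triethyl orthoformate, CCOC(OCC)OCC
Why: Acid-catalysed ketalisation of the ketone and loss of ethanol give the β-ethoxy enoate (enol ether formation); double-bond isomers, including any but-3-enoate, are inconsequential because all give the same dienolate in step 3.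

Step 3
Reactants: 5 ethyl 3-ethoxy-2-(propan-2-yl)but-2-enoate
Product: 6 [1,3-diethoxy-2-(propan-2-yl)buta-1,3-dien-1-yl]oxy(trimethyl)silane (ketene-acetal geometry mixed)
Conditions: LiN(i-Pr)2, THF, −78 °C; Me3SiCl, −78 → 0 °C
Reagents that add atoms: chlorotrimethylsilane, C[Si](C)(C)Cl
Why: γ-Deprotonation to the extended dienolate and O-silylation (silyl ketene acetal formation) give the 1-alkoxy-1-silyloxy-3-alkoxy diene, which is used freshly distilled.

Step 4
Reactants: 3 ethyl (1R)-2-methylcycloprop-2-ene-1-carboxylate; 6 [1,3-diethoxy-2-(propan-2-yl)buta-1,3-dien-1-yl]oxy(trimethyl)silane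
Product: 8 ethyl (1R,6R,7R)-4-ethoxy-6-methyl-2-oxo-3-(propan-2-yl)bicyclo[4.1.0]hept-3-ene-7-carboxylate, via silyl ketal cycloadduct 7 (not isolated)
Conditions: neat, 25 → 50 °C, Ar; then Bu4NF, AcOH, THF, 0 °C
Reagents that add atoms: none
Why: A concerted suprafacial [4+2] cycloaddition in which release of cyclopropene strain makes up for the lack of a conjugating acceptor; the closest known reaction type is the Diels–Alder reaction of cycloprop-2-ene-1-carboxylic acid derivatives with acyclic dienes. The six-membered ring is closed by intermolecular cycloaddition that forms C1–C2 and C5–C6 together, so the fusion is necessarily cis. The diene adds to the face of 3 opposite the ester on the sp3 carbon, so the existing C7 stereocentre fixes C1 and C6 and the ester ends exo. The required regiochemistry (CH2 terminus to the methyl-bearing carbon) should follow from pairing the bulky, fully substituted ketene-acetal terminus with the unsubstituted alkene carbon. C2 of 7 forms as an epimer mixture and endo or exo approach is immaterial, because buffered fluoride then removes the silyl group and the resulting alkoxide expels ethoxide. This unveils the C2 ketone regiospecifically while the C4 enol ether remains as a vinylogous ester.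

Step 5
Reactants: 8 ethyl (1R,6R,7R)-4-ethoxy-6-methyl-2-oxo-3-(propan-2-yl)bicyclo[4.1.0]hept-3-ene-7-carboxylate
Product: 10 (1R,6R,7R)-7-(hydroxymethyl)-6-methyl-3-(propan-2-yl)bicyclo[4.1.0]hept-2-en-4-one, via enol ether diol 9 (not isolated)
Conditions: LiAlH4, Et2O, 0 °C; then 0.5 M aq. H2SO4, THF, 0 °C → 25 °C
Reagents that add atoms: water, O
Why: Hydride reduces the ester and adds 1,2 to the vinylogous ester; aqueous acid then converts the allylic alcohol–enol ether into the enone (Stork–Danheiser transposition), moving the carbonyl to C4 and the alkene to C2=C3. The C2 carbinol centre of 9 is lost again, so its configuration does not matter.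

Step 6
Reactants: 10 (1R,6R,7R)-7-(hydroxymethyl)-6-methyl-3-(propan-2-yl)bicyclo[4.1.0]hept-2-en-4-one
Product: 11 (1R,2S,3S,6S,7R)-2,3-epoxy-7-(hydroxymethyl)-6-methyl-3-(propan-2-yl)bicyclo[4.1.0]heptan-4-one (oxirane on the α face)
Conditions: 30% aq. H2O2, NaOH (cat.), MeOH, 0 °C
Reagents that add atoms: hydrogen peroxide, OO
Why: Weitz–Scheffer nucleophilic epoxidation; hydroperoxide adds to C2 on the α face, anti to the C1–C7 bond of the adjacent cyclopropane, and the enolate closes the oxirane, so both new C–O bonds are α.

Step 7
Reactants: 11 (1R,2S,3S,6S,7R)-2,3-epoxy-7-(hydroxymethyl)-6-methyl-3-(propan-2-yl)bicyclo[4.1.0]heptan-4-one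
Product: 12 (1R,2S,3S,6S,7R)-2-hydroxy-7-(hydroxymethyl)-6-methyl-3-(propan-2-yl)bicyclo[4.1.0]heptan-4-one
Conditions: SmI2 (2.5 equiv), THF–MeOH, −90 °C
Reagents that add atoms: none
Why: Two-electron reductive opening of the α,β-epoxy ketone cleaves the C3–O bond and leaves the C2 oxygen α. The samarium enolate should be protonated at C3 from the β face, anti to the pseudoaxial C2 alkoxide, which puts isopropyl α and cis to the hydroxyl. No radical or anion develops at C2, so the cyclopropane is not at risk.

Step 8
Reactants: 12 (1R,2S,3S,6S,7R)-2-hydroxy-7-(hydroxymethyl)-6-methyl-3-(propan-2-yl)bicyclo[4.1.0]heptan-4-one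
Product: 13 (1R,2S,3S,6S,7R)-6-methyl-3-(propan-2-yl)-2-(triethylsilyloxy)-7-[(triethylsilyloxy)methyl]bicyclo[4.1.0]heptan-4-one
Conditions: Et3SiOTf, 2,6-lutidine, CH2Cl2, −78 °C
Reagents that add atoms: triethylsilyl trifluoromethanesulfonate, CC[Si](CC)(CC)OS(=O)(=O)C(F)(F)F
Why: Silyl triflate silylation of both hydroxyls at low temperature with a hindered base, conditions under which the β-silyloxy ketone should neither enolise nor epimerise at C3.

Step 9
Reactants: 13 (1R,2S,3S,6S,7R)-6-methyl-3-(propan-2-yl)-2-(triethylsilyloxy)-7-[(triethylsilyloxy)methyl]bicyclo[4.1.0]heptan-4-one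
Product: 14 (1R,2S,3R,4R,6S,7R)-6-methyl-3-(propan-2-yl)-2-(triethylsilyloxy)-7-[(triethylsilyloxy)methyl]bicyclo[4.1.0]heptan-4-ol
Conditions: LiBH(s-Bu)3, THF, −78 °C; then H2O
Reagents that add atoms: none
Why: Bulky trialkylborohydride reduction with equatorial attack, the selectivity that turns 2-alkylcyclohexanones into cis alcohols. With isopropyl equatorial the equatorial direction is the β face, and the α face is further shielded by the syn-axial C2 silyl ether, so the C4 hydroxyl should come out α, cis to isopropyl.

Step 10
Reactants: 14 (1R,2S,3R,4R,6S,7R)-6-methyl-3-(propan-2-yl)-2-(triethylsilyloxy)-7-[(triethylsilyloxy)methyl]bicyclo[4.1.0]heptan-4-ol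
Product: 15 (1R,2S,3R,4R,6S,7R)-7-(hydroxymethyl)-6-methyl-3-(propan-2-yl)-2-(triethylsilyloxy)bicyclo[4.1.0]heptan-4-ol
Conditions: PPTS (cat.), MeOH–CH2Cl2, −10 °C
Reagents that add atoms: none
Why: Acid-catalysed methanolysis (selective desilylation) removes the unhindered primary silyl ether much faster than the secondary one flanked by the cyclopropane and the isopropyl-bearing carbon.

Step 11
Reactants: 15 (1R,2S,3R,4R,6S,7R)-7-(hydroxymethyl)-6-methyl-3-(propan-2-yl)-2-(triethylsilyloxy)bicyclo[4.1.0]heptan-4-ol
Product: 16 (1R,2S,3R,4R,6R,7R)-4-hydroxy-6-methyl-3-(propan-2-yl)-2-(triethylsilyloxy)bicyclo[4.1.0]heptane-7-carbaldehyde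
Conditions: TEMPO (cat.), PhI(OAc)2, CH2Cl2, 25 °C
Reagents that add atoms: none
Why: Oxoammonium (TEMPO) oxidation is selective for the primary alcohol over the hindered axial secondary one and stops at the aldehyde. The exo aldehyde points away from the ring and cannot reach the C4 hydroxyl to form a lactol.

Step 12
Reactants: 16 (1R,2S,3R,4R,6R,7R)-4-hydroxy-6-methyl-3-(propan-2-yl)-2-(triethylsilyloxy)bicyclo[4.1.0]heptane-7-carbaldehyde; 17 1-(triphenyl-λ5-phosphanylidene)propan-2-one
Product: 18 (3E)-4-[(1R,2S,3R,4R,6S,7R)-4-hydroxy-6-methyl-3-(propan-2-yl)-2-(triethylsilyloxy)bicyclo[4.1.0]heptan-7-yl]but-3-en-2-one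
Conditions: CH2Cl2, 40 °C
Reagents that add atoms: none
Why: Wittig olefination with a stabilised ylide gives the (E)-enone and brings in the last three chain carbons; the ylide tolerates the free hydroxyl, and the exo aldehyde has no driving force to epimerise.

Step 13
Reactants: 18 (3E)-4-[(1R,2S,3R,4R,6S,7R)-4-hydroxy-6-methyl-3-(propan-2-yl)-2-(triethylsilyloxy)bicyclo[4.1.0]heptan-7-yl]but-3-en-2-one
Product: 19 4-[(1R,2S,3R,4R,6S,7R)-4-hydroxy-6-methyl-3-(propan-2-yl)-2-(triethylsilyloxy)bicyclo[4.1.0]heptan-7-yl]butan-2-one
Conditions: [(Ph3P)CuH]6, wet C6H6, 25 °C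
Reagents that add atoms: none
Why: Copper hydride conjugate reduction (1,4-hydride addition, then protonation of the copper enolate) leaves the saturated ketone, the cyclopropane and the silyl ether untouched; no radical is formed next to the three-membered ring.

Step 14
Reactants: 19 4-[(1R,2S,3R,4R,6S,7R)-4-hydroxy-6-methyl-3-(propan-2-yl)-2-(triethylsilyloxy)bicyclo[4.1.0]heptan-7-yl]butan-2-one; 20 3-phenylprop-2-ynoyl chloride
Product: 21 (1R,2S,3R,4R,6S,7R)-6-methyl-7-(3-oxobutyl)-3-(propan-2-yl)-2-(triethylsilyloxy)bicyclo[4.1.0]heptan-4-yl 3-phenylprop-2-ynoate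
Conditions: pyridine, DMAP (cat.), CH2Cl2, 0 → 25 °C
Reagents that add atoms: none
Why: Acylation of a secondary alcohol by an acid chloride under nucleophilic catalysis; the slim ynoyl chloride suits the hindered hydroxyl, which can also react through the ring-flipped conformer in which it is equatorial.

Step 15
Reactants: 21 (1R,2S,3R,4R,6S,7R)-6-methyl-7-(3-oxobutyl)-3-(propan-2-yl)-2-(triethylsilyloxy)bicyclo[4.1.0]heptan-4-yl 3-phenylprop-2-ynoate
Product: 22 (1R,2S,3R,4R,6S,7R)-6-methyl-7-(3-oxobutyl)-3-(propan-2-yl)-2-(triethylsilyloxy)bicyclo[4.1.0]heptan-4-yl (2Z)-3-phenylprop-2-enoate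
Conditions: H2 (1 atm), Pd/CaCO3 poisoned with Pb(OAc)2, quinoline, EtOAc, 25 °C
Reagents that add atoms: none
Why: Semihydrogenation of the ynoate on lead-poisoned palladium adds both hydrogens syn and should give the (Z)-cinnamate; the ketone, cyclopropane and silyl ether are inert under these conditions.

Step 16
Reactants: 22 (1R,2S,3R,4R,6S,7R)-6-methyl-7-(3-oxobutyl)-3-(propan-2-yl)-2-(triethylsilyloxy)bicyclo[4.1.0]heptan-4-yl (2Z)-3-phenylprop-2-enoate
Product: 23 (1R,2S,3S,4R,6S,7R)-2-hydroxy-6-methyl-7-(3-oxobutyl)-3-(propan-2-yl)bicyclo[4.1.0]heptan-4-yl (2Z)-3-phenylprop-2-enoate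
Conditions: HF·pyridine, THF, 0 °C
Reagents that add atoms: none
Why: Fluoride-mediated desilylation under buffered, non-basic conditions frees the C2 hydroxyl while avoiding acyl migration from O4, Z→E isomerisation and ionisation of the cyclopropylcarbinol.

## Compound list

1 | propyne | CC#C | starting material
2 | ethyl diazoacetate | CCOC(=O)C=[N+]=[N-] | starting material
3 | ethyl (1R)-2-methylcycloprop-2-ene-1-carboxylate | CCOC(=O)[C@@H]1C=C1C | intermediate
4 | ethyl 2-acetyl-3-methylbutanoate (ethyl 2-isopropylacetoacetate) | CCOC(=O)C(C(C)C)C(C)=O | starting material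
5 | ethyl 3-ethoxy-2-(propan-2-yl)but-2-enoate, E/Z mixture | CCOC(=O)C(C(C)C)=C(C)OCC | intermediate
6 | [1,3-diethoxy-2-(propan-2-yl)buta-1,3-dien-1-yl]oxy(trimethyl)silane, ketene-acetal geometry mixed | C=C(OCC)C(C(C)C)=C(OCC)O[Si](C)(C)C | intermediate
7 | ethyl (1R,6R,7R)-2,4-diethoxy-6-methyl-3-(propan-2-yl)-2-(trimethylsilyloxy)bicyclo[4.1.0]hept-3-ene-7-carboxylate, 7-exo ester, both C2 epimers | CCOC(=O)[C@@H]1[C@H]2C(OCC)(O[Si](C)(C)C)C(C(C)C)=C(OCC)C[C@]21C | intermediate (not isolated)
8 | ethyl (1R,6R,7R)-4-ethoxy-6-methyl-2-oxo-3-(propan-2-yl)bicyclo[4.1.0]hept-3-ene-7-carboxylate | CCOC(=O)[C@@H]1[C@H]2C(=O)C(C(C)C)=C(OCC)C[C@]21C | intermediate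
9 | (1R,6S,7R)-4-ethoxy-7-(hydroxymethyl)-6-methyl-3-(propan-2-yl)bicyclo[4.1.0]hept-3-en-2-ol, C2 epimers, present as its aluminium alkoxide | OC[C@@H]1[C@H]2C(O)C(C(C)C)=C(OCC)C[C@]21C | intermediate (not isolated)
10 | (1R,6R,7R)-7-(hydroxymethyl)-6-methyl-3-(propan-2-yl)bicyclo[4.1.0]hept-2-en-4-one | OC[C@@H]1[C@H]2C=C(C(C)C)C(=O)C[C@]21C | intermediate
11 | (1R,2S,3S,6S,7R)-2,3-epoxy-7-(hydroxymethyl)-6-methyl-3-(propan-2-yl)bicyclo[4.1.0]heptan-4-one, oxirane α | OC[C@@H]1[C@H]2[C@@H]3O[C@]3(C(C)C)C(=O)C[C@]21C | intermediate
12 | (1R,2S,3S,6S,7R)-2-hydroxy-7-(hydroxymethyl)-6-methyl-3-(propan-2-yl)bicyclo[4.1.0]heptan-4-one | OC[C@@H]1[C@H]2[C@H](O)[C@H](C(C)C)C(=O)C[C@]21C | intermediate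
13 | (1R,2S,3S,6S,7R)-6-methyl-3-(propan-2-yl)-2-(triethylsilyloxy)-7-[(triethylsilyloxy)methyl]bicyclo[4.1.0]heptan-4-one | CC[Si](CC)(CC)OC[C@@H]1[C@H]2[C@H](O[Si](CC)(CC)CC)[C@H](C(C)C)C(=O)C[C@]21C | intermediate
14 | (1R,2S,3R,4R,6S,7R)-6-methyl-3-(propan-2-yl)-2-(triethylsilyloxy)-7-[(triethylsilyloxy)methyl]bicyclo[4.1.0]heptan-4-ol | CC[Si](CC)(CC)OC[C@@H]1[C@H]2[C@H](O[Si](CC)(CC)CC)[C@H](C(C)C)[C@H](O)C[C@]21C | intermediate
15 | (1R,2S,3R,4R,6S,7R)-7-(hydroxymethyl)-6-methyl-3-(propan-2-yl)-2-(triethylsilyloxy)bicyclo[4.1.0]heptan-4-ol | OC[C@@H]1[C@H]2[C@H](O[Si](CC)(CC)CC)[C@H](C(C)C)[C@H](O)C[C@]21C | intermediate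
16 | (1R,2S,3R,4R,6R,7R)-4-hydroxy-6-methyl-3-(propan-2-yl)-2-(triethylsilyloxy)bicyclo[4.1.0]heptane-7-carbaldehyde | O=C[C@@H]1[C@H]2[C@H](O[Si](CC)(CC)CC)[C@H](C(C)C)[C@H](O)C[C@]21C | intermediate
17 | 1-(triphenyl-λ5-phosphanylidene)propan-2-one | CC(=O)C=P(c1ccccc1)(c1ccccc1)c1ccccc1 | starting material
18 | (3E)-4-[(1R,2S,3R,4R,6S,7R)-4-hydroxy-6-methyl-3-(propan-2-yl)-2-(triethylsilyloxy)bicyclo[4.1.0]heptan-7-yl]but-3-en-2-one | CC(=O)/C=C/[C@@H]1[C@H]2[C@H](O[Si](CC)(CC)CC)[C@H](C(C)C)[C@H](O)C[C@]21C | intermediate
19 | 4-[(1R,2S,3R,4R,6S,7R)-4-hydroxy-6-methyl-3-(propan-2-yl)-2-(triethylsilyloxy)bicyclo[4.1.0]heptan-7-yl]butan-2-one | CC(=O)CC[C@@H]1[C@H]2[C@H](O[Si](CC)(CC)CC)[C@H](C(C)C)[C@H](O)C[C@]21C | intermediate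
20 | 3-phenylprop-2-ynoyl chloride | O=C(Cl)C#Cc1ccccc1 | starting material
21 | (1R,2S,3R,4R,6S,7R)-6-methyl-7-(3-oxobutyl)-3-(propan-2-yl)-2-(triethylsilyloxy)bicyclo[4.1.0]heptan-4-yl 3-phenylprop-2-ynoate | CC(=O)CC[C@@H]1[C@H]2[C@H](O[Si](CC)(CC)CC)[C@H](C(C)C)[C@H](OC(=O)C#Cc3ccccc3)C[C@]21C | intermediate
22 | (1R,2S,3R,4R,6S,7R)-6-methyl-7-(3-oxobutyl)-3-(propan-2-yl)-2-(triethylsilyloxy)bicyclo[4.1.0]heptan-4-yl (2Z)-3-phenylprop-2-enoate | CC(=O)CC[C@@H]1[C@H]2[C@H](O[Si](CC)(CC)CC)[C@H](C(C)C)[C@H](OC(=O)/C=C\c3ccccc3)C[C@]21C | intermediate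
23 | (1R,2S,3S,4R,6S,7R)-2-hydroxy-6-methyl-7-(3-oxobutyl)-3-(propan-2-yl)bicyclo[4.1.0]heptan-4-yl (2Z)-3-phenylprop-2-enoate (CNP0217452.3) | CC(=O)CC[C@@H]1[C@H]2[C@H](O)[C@H](C(C)C)[C@H](OC(=O)/C=C\c3ccccc3)C[C@]21C | target

## Step count and least certain steps

Total: 16 steps. Longest linear sequence: 15 steps (from 4 through steps 2 to 16); the cyclopropene branch is 1 step.

**Step 4 (key step).** The cycloaddition of a tetrasubstituted diene with an unactivated, methyl-substituted cyclopropene may be slow. Ene-type self-reaction of the cyclopropene and decomposition of the diene could then compete, the regiochemistry could leak, and adventitious acid could unmask the adduct in the wrong sense. The fallback replaces the ester by an imide, a dienophile class known to react readily with acyclic dienes, and sets out from 3. Saponification (LiOH, aq. THF) gives (1R)-2-methylcycloprop-2-ene-1-carboxylic acid F1. The pivaloyl mixed anhydride of F1 with lithiated (4S)-4-phenyl-1,3-oxazolidin-2-one gives the N-acyl oxazolidinone F2. Cycloaddition of F2 with 6 gives the imide silyl ketal cycloadduct F3, which buffered fluoride collapses to the imide vinylogous ester F4. LiAlH4 followed by aqueous acid cleaves the auxiliary, reduces C7 to the hydroxymethyl level and transposes the enone, so the fallback returns to the route at 10.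

**Step 7.** The samarium enolate may be protonated on the α face (for example by methanol held on the neighbouring samarium alkoxide), or C3 may later epimerise toward the more stable trans arrangement; either would carry the wrong C3 configuration into step 9. The fallback sets C3 by a stereospecific syn addition and sets out from 11. Wharton transposition (N2H4·H2O, AcOH cat., MeOH) gives the allylic alcohol (1R,2S,6S,7R)-7-(hydroxymethyl)-6-methyl-3-(propan-2-yl)bicyclo[4.1.0]hept-3-en-2-ol F5. Silylation (Et3SiOTf, 2,6-lutidine) gives the bis(triethylsilyl) ether F6. Hydroboration–oxidation (BH3·THF; NaOH, H2O2) anti to the allylic silyl ether adds H to C3 and boron to C4 from the β face, giving the 4β-alcohol F7 with isopropyl α. Swern oxidation of F7 returns to the route at 13.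

**Step 1.** Enantioinduction may be incomplete with so small an alkyne and a small diazo ester. The fallback is a resolution and sets out from 1 and 2. Rh2(OAc)4 gives racemic ethyl 2-methylcycloprop-2-ene-1-carboxylate F8, and saponification gives the racemic acid F9. Coupling with (4S)-4-phenyl-1,3-oxazolidin-2-one as above gives the imide F2 and its (1S)-diastereomer F10, which are separated by chromatography. Ethanolysis of F2 with EtOMgBr returns to the route at 3; alternatively F2 is carried on as in the fallback to step 4.

**Step 15.** The semihydrogenation may over-reduce to the saturated ester or isomerise Z to E on the catalyst. The fallback builds the alkene by olefination and sets out from 19. Esterification with (diphenoxyphosphoryl)acetic acid (DCC, DMAP) gives the phosphonoacetate F11. Z-selective Horner–Wadsworth–Emmons olefination of F11 with benzaldehyde (NaH, THF, −78 °C) returns to the route at 22.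

## Further compounds

F1 | step 4 | (1R)-2-methylcycloprop-2-ene-1-carboxylic acid | OC(=O)[C@@H]1C=C1C
F2 | step 4 | (4S)-3-[(1R)-2-methylcycloprop-2-ene-1-carbonyl]-4-phenyl-1,3-oxazolidin-2-one | O=C([C@@H]1C=C1C)N1[C@@H](c2ccccc2)COC1=O
F3 | step 4 | imide silyl ketal cycloadduct, 7-exo acyl oxazolidinone, both C2 epimers (not isolated) | O=C([C@@H]1[C@H]2C(OCC)(O[Si](C)(C)C)C(C(C)C)=C(OCC)C[C@]21C)N1[C@@H](c2ccccc2)COC1=O
F4 | step 4 | (4S)-3-{[4-ethoxy-6-methyl-2-oxo-3-(propan-2-yl)bicyclo[4.1.0]hept-3-en-7-yl]carbonyl}-4-phenyl-1,3-oxazolidin-2-one, ring configuration as in 8 | O=C([C@@H]1[C@H]2C(=O)C(C(C)C)=C(OCC)C[C@]21C)N1[C@@H](c2ccccc2)COC1=O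
F5 | step 7 | (1R,2S,6S,7R)-7-(hydroxymethyl)-6-methyl-3-(propan-2-yl)bicyclo[4.1.0]hept-3-en-2-ol, 2α-hydroxyl | OC[C@@H]1[C@H]2[C@H](O)C(C(C)C)=CC[C@]21C
F6 | step 7 | bis(triethylsilyl) ether of F5 | CC[Si](CC)(CC)OC[C@@H]1[C@H]2[C@H](O[Si](CC)(CC)CC)C(C(C)C)=CC[C@]21C
F7 | step 7 | 4β-alcohol: 6-methyl-3α-(propan-2-yl)-2α-(triethylsilyloxy)-7-exo-[(triethylsilyloxy)methyl]bicyclo[4.1.0]heptan-4β-ol | CC[Si](CC)(CC)OC[C@@H]1[C@H]2[C@H](O[Si](CC)(CC)CC)[C@H](C(C)C)[C@@H](O)C[C@]21C
F8 | step 1 | racemic ethyl 2-methylcycloprop-2-ene-1-carboxylate | CCOC(=O)C1C=C1C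
F9 | step 1 | racemic 2-methylcycloprop-2-ene-1-carboxylic acid | OC(=O)C1C=C1C
F10 | step 1 | (4S)-3-[(1S)-2-methylcycloprop-2-ene-1-carbonyl]-4-phenyl-1,3-oxazolidin-2-one | O=C([C@H]1C=C1C)N1[C@@H](c2ccccc2)COC1=O
F11 | step 15 | (1R,2S,3R,4R,6S,7R)-6-methyl-7-(3-oxobutyl)-3-(propan-2-yl)-2-(triethylsilyloxy)bicyclo[4.1.0]heptan-4-yl 2-(diphenoxyphosphoryl)acetate | CC(=O)CC[C@@H]1[C@H]2[C@H](O[Si](CC)(CC)CC)[C@H](C(C)C)[C@H](OC(=O)CP(=O)(Oc3ccccc3)Oc3ccccc3)C[C@]21C
A1 | alternative 1 | cyclopropene with CH2OSi(t-Bu)Ph2 on the sp3 carbon and a 2-(4-methoxybenzyloxy)ethyl arm on the alkene | C1=C(CCOCc2ccc(OC)cc2)[C@@H]1CO[Si](c1ccccc1)(c1ccccc1)C(C)(C)C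
A2 | alternative 1 | trisubstituted cyclopropane with C6 methyl, C7 3-oxobutyl chain and two differentiated arms | CC(=O)CC[C@@H]1[C@@H](CO[Si](c2ccccc2)(c2ccccc2)C(C)(C)C)[C@@]1(C)CCOCc2ccc(OC)cc2
A3 | alternative 2 | 3-[(tert-butyldimethylsilyl)oxy]-5-[(1E)-3-chloroprop-1-en-1-yl]-5-methyl-2-(propan-2-yl)cyclohexan-1-one | ClC/C=C/[C@]1(C)C[C@@H](O[Si](C)(C)C(C)(C)C)[C@@H](C(C)C)C(=O)C1
A4 | alternative 2 | 4-[(tert-butyldimethylsilyl)oxy]-7-ethenyl-6-methyl-3-(propan-2-yl)bicyclo[4.1.0]heptan-2-one | C=C[C@@H]1[C@H]2C(=O)[C@H](C(C)C)[C@H](O[Si](C)(C)C(C)(C)C)C[C@]21C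
A5 | alternative 3 | 3-[(tert-butyldimethylsilyl)oxy]-7-(2-methyl-1,3-dioxolan-2-yl)-2-(propan-2-yl)-4-(prop-1-en-2-yl)-5-(tributylstannyl)heptanal, tin-bearing carbon unassigned | CC1(OCCO1)CCC([Sn](CCCC)(CCCC)CCCC)[C@H](C(C)=C)[C@H](O[Si](C)(C)C(C)(C)C)[C@H](C(C)C)C=O
A6 | alternative 3 | bicyclo[4.1.0]heptan-4-ol with C2 silyl ether and side-chain dioxolane | CC4(OCCO4)CC[C@@H]1[C@H]2[C@H](O[Si](C)(C)C(C)(C)C)[C@H](C(C)C)[C@H](O)C[C@]21C
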